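**Retrosynthetic overview**
1. Target ⇐ bis(O‑benzyl), bis(O‑TBS) tetrahydrofuran, by desilylation and then hydrogenolysis.
2. Tetrahydrofuran ring (C9–O–C9′) ⇐ cyclodehydration of a 2,3‑disubstituted butane‑1,4‑diol ⇐ reduction of a trans‑α,β‑disubstituted γ‑butyrolactone.
3. C8′–C7′ bond ⇐ anti‑selective aldol of the lithium enolate of a β‑substituted γ‑butyrolactone with O‑benzylvanillin, trans to the β‑substituent.
4. β‑Substituted lactone ⇐ alkene cleavage and lactol oxidation of a pentenol ⇐ C7–C8 bond by Evans syn‑aldol of an N‑pent‑4‑enoyl oxazolidinone with O‑benzylvanillin.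
5. Ring order: temporary γ‑lactone first (lactol, then lactone), tetrahydrofuran last; both arenes are bought.

Assumption: the target SMILES is read as (7S,8R,8′R,7′R) in lignan numbering (C7/C7′ carbinol carbons, C8/C8′ ring CH, C9/C9′ ring CH2); Ar = 4‑(benzyloxy)‑3‑methoxyphenyl, TBS = tert‑butyldimethylsilyl; 1, 2 and 5 are bought.

**Route**

Step 1
Reactants: 1 (S)‑4‑benzyl‑1,3‑oxazolidin‑2‑one; 2 pent‑4‑enoyl chloride
Product: 4 (S)‑4‑benzyl‑3‑(pent‑4‑enoyl)‑1,3‑oxazolidin‑2‑one, via N‑lithio oxazolidinone 3 (not isolated)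
Conditions: n‑BuLi, THF, −78 °C; then 2, −78 → 0 °C
Reagents that add atoms: none
Why: N‑acylation of the lithiated oxazolidinone by an acid chloride (Evans auxiliary loading) is fast and clean and creates no stereocentre.

Step 2
Reactants: 4 (S)‑4‑benzyl‑3‑(pent‑4‑enoyl)‑1,3‑oxazolidin‑2‑one; 5 4‑(benzyloxy)‑3‑methoxybenzaldehyde (O‑benzylvanillin)
Product: 7 (S)‑4‑benzyl‑3‑[(S)‑2‑[(S)‑Ar(hydroxy)methyl]pent‑4‑enoyl]‑1,3‑oxazolidin‑2‑one, via Z‑dibutylboron enolate 6 (not isolated)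
Conditions: Bu2BOTf, i‑Pr2NEt, CH2Cl2, 0 °C; then 5, −78 → 0 °C; pH 7 buffer, MeOH, 30% H2O2, 0 °C
Reagents that add atoms: none
Why: Evans syn‑aldol, in which the Z‑boron enolate reacts through a closed Zimmerman–Traxler chair on the face away from the auxiliary benzyl group and so sets C8 and C7 (S) together as the "Evans syn" pair.

Step 3
Reactants: 7 the syn‑aldol adduct
Product: 8 (S)‑4‑benzyl‑3‑[(S)‑2‑[(S)‑Ar(OTBS)methyl]pent‑4‑enoyl]‑1,3‑oxazolidin‑2‑one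
Conditions: TBSOTf, 2,6‑lutidine, CH2Cl2, 0 °C
Reagents that add atoms: tert‑butyldimethylsilyl triflate, CC(C)(C)[Si](C)(C)OS(=O)(=O)C(F)(F)F
Why: Silylation with a silyl triflate and a hindered pyridine base protects the benzylic alcohol without epimerising the imide α‑centre.

Step 4
Reactants: 8 the O‑TBS imide
Product: 9 (R)‑2‑[(S)‑Ar(OTBS)methyl]pent‑4‑en‑1‑ol
Conditions: LiBH4, MeOH (1 equiv), THF, 0 °C
Reagents that add atoms: none
Why: Reductive cleavage of the imide, in which borohydride attacks the lithium‑activated exocyclic carbonyl, releases the recoverable auxiliary and gives the C9 alcohol with both stereocentres untouched.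

Step 5
Reactants: 9 (R)‑2‑[(S)‑Ar(OTBS)methyl]pent‑4‑en‑1‑ol
Product: 12 (4R)‑4‑[(S)‑Ar(OTBS)methyl]oxolan‑2‑ol (lactol as anomer mixture), via triol 10 (not isolated), via hydroxy aldehyde 11 (not isolated)
Conditions: OsO4 (2 mol%), NaIO4, 2,6‑lutidine, dioxane–H2O (3:1), rt
Reagents that add atoms: osmium tetroxide, O=[Os](=O)(=O)=O (its oxygen ends as the lactol OH); sodium periodate, [Na+].[O-]I(=O)(=O)=O (regenerates it)
Why: Lemieux–Johnson oxidation (dihydroxylation, periodate cleavage) gives the aldehyde, which closes 5‑exo onto the C9 hydroxyl; 2,6‑lutidine suppresses over‑oxidation and C8 is not touched.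

Step 6
Reactants: 12 the lactol
Product: 13 (R)‑4‑[(S)‑Ar(OTBS)methyl]oxolan‑2‑one
Conditions: TPAP (5 mol%), NMO, 4 Å MS, CH2Cl2, rt
Reagents that add atoms: none
Why: Ley–Griffith oxidation converts the lactol to the γ‑lactone under neutral conditions that spare the silyl ether, the benzyl ether and C8.

Step 7
Reactants: 13 (R)‑4‑[(S)‑Ar(OTBS)methyl]oxolan‑2‑one; 5 4‑(benzyloxy)‑3‑methoxybenzaldehyde
Product: 15 (3S,4R)‑3‑[(R)‑Ar(hydroxy)methyl]‑4‑[(S)‑Ar(OTBS)methyl]oxolan‑2‑one, via lithium enolate 14 (not isolated)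
Conditions: LDA, THF, −78 °C, 45 min; then 5, −78 °C, 30 min; AcOH quench at −78 °C
Reagents that add atoms: none
Why: Kinetic aldol addition of the lactone lithium enolate (necessarily E), in which the aldehyde enters anti to the bulky C8 substituent (3,4‑trans) and the Zimmerman–Traxler chair of an E‑enolate gives the anti carbinol, (R) at C7′; the minor C7′ epimer is removed by chromatography.

Step 8
Reactants: 15 the aldol lactone
Product: 16 (3S,4R)‑3‑[(R)‑Ar(OTBS)methyl]‑4‑[(S)‑Ar(OTBS)methyl]oxolan‑2‑one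
Conditions: TBSOTf, 2,6‑lutidine, CH2Cl2, −78 → 0 °C
Reagents that add atoms: tert‑butyldimethylsilyl triflate, CC(C)(C)[Si](C)(C)OS(=O)(=O)C(F)(F)F
Why: Low‑temperature silylation caps the C7′ hydroxyl before it can undergo retro‑aldol cleavage or compete in the later ring closure.

Step 9
Reactants: 16 the bis‑silylated lactone
Product: 17 (2R,3R)‑2‑[(S)‑Ar(OTBS)methyl]‑3‑[(R)‑Ar(OTBS)methyl]butane‑1,4‑diol
Conditions: LiBH4, MeOH (2 equiv), THF, 0 °C → rt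
Reagents that add atoms: none
Why: Borohydride reduction of the lactone gives the 1,4‑diol; LiBH4 is used in place of LiAlH4 so the neighbouring silyl ethers neither migrate nor cleave, and no stereocentre is involved.

Step 10
Reactants: 17 the 1,4‑diol
Product: 19 (3R,4R)‑3‑[(S)‑Ar(OTBS)methyl]‑4‑[(R)‑Ar(OTBS)methyl]oxolane, via cyclic dialkoxytriphenylphosphorane 18 (not isolated)
Conditions: PPh3, DIAD, THF, 0 °C → rt
Reagents that add atoms: none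
Why: Mitsunobu cyclodehydration activates one primary oxygen on phosphorus and the other displaces it 5‑exo‑tet, so the ring closes at primary carbons only and no stereocentre is affected.

Step 11
Reactants: 19 the bis‑silylated tetrahydrofuran
Product: 20 (S)‑Ar[(3R,4R)‑4‑[(R)‑Ar(hydroxy)methyl]oxolan‑3‑yl]methanol
Conditions: TBAF, THF, rt
Reagents that add atoms: none
Why: Fluoride desilylation frees both benzylic alcohols under non‑acidic conditions, which avoids ionisation of the electron‑rich benzylic carbinols.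

Step 12
Reactants: 20 the bis(O‑benzyl) diol
Product: 21 4‑[(S)‑hydroxy[(3R,4R)‑4‑[(R)‑hydroxy(4‑hydroxy‑3‑methoxyphenyl)methyl]oxolan‑3‑yl]methyl]‑2‑methoxyphenol (target)
Conditions: H2 (1 atm), 10% Pd/C, EtOAc, rt, stopped when 20 is consumed
Reagents that add atoms: none
Why: Catalytic hydrogenolysis cleaves aryl benzyl ethers much faster than the C–O bonds of secondary benzylic alcohols in neutral EtOAc, so the phenols are unmasked with all four stereocentres retained.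

**Compound list**
1 | (S)‑4‑benzyl‑1,3‑oxazolidin‑2‑one | O=C1N[C@@H](Cc2ccccc2)CO1 | starting material
2 | pent‑4‑enoyl chloride | C=CCCC(=O)Cl | starting material
3 | lithium (S)‑4‑benzyl‑2‑oxo‑1,3‑oxazolidin‑3‑ide | [Li+].O=C1[N-][C@@H](Cc2ccccc2)CO1 | intermediate (not isolated)
4 | (S)‑4‑benzyl‑3‑(pent‑4‑enoyl)‑1,3‑oxazolidin‑2‑one | C=CCCC(=O)N1[C@@H](Cc2ccccc2)COC1=O | intermediate
5 | 4‑(benzyloxy)‑3‑methoxybenzaldehyde | COc1cc(C=O)ccc1OCc1ccccc1 | starting material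
6 | (S)‑4‑benzyl‑3‑[(Z)‑1‑[(dibutylboranyl)oxy]penta‑1,4‑dien‑1‑yl]‑1,3‑oxazolidin‑2‑one | C=CC/C=C(\OB(CCCC)CCCC)N1[C@@H](Cc2ccccc2)COC1=O | intermediate (not isolated)
7 | (S)‑4‑benzyl‑3‑[(S)‑2‑[(S)‑[4‑(benzyloxy)‑3‑methoxyphenyl](hydroxy)methyl]pent‑4‑enoyl]‑1,3‑oxazolidin‑2‑one | C=CC[C@@H]([C@H](O)c1ccc(OCc2ccccc2)c(OC)c1)C(=O)N1[C@@H](Cc2ccccc2)COC1=O | intermediate
8 | (S)‑4‑benzyl‑3‑[(S)‑2‑[(S)‑[4‑(benzyloxy)‑3‑methoxyphenyl][(tert‑butyldimethylsilyl)oxy]methyl]pent‑4‑enoyl]‑1,3‑oxazolidin‑2‑one | C=CC[C@@H]([C@H](O[Si](C)(C)C(C)(C)C)c1ccc(OCc2ccccc2)c(OC)c1)C(=O)N1[C@@H](Cc2ccccc2)COC1=O | intermediate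
9 | (R)‑2‑[(S)‑[4‑(benzyloxy)‑3‑methoxyphenyl][(tert‑butyldimethylsilyl)oxy]methyl]pent‑4‑en‑1‑ol | C=CC[C@@H]([C@H](O[Si](C)(C)C(C)(C)C)c1ccc(OCc2ccccc2)c(OC)c1)CO | intermediate
10 | (2R)‑2‑[(S)‑[4‑(benzyloxy)‑3‑methoxyphenyl][(tert‑butyldimethylsilyl)oxy]methyl]pentane‑1,4,5‑triol (both C4 epimers) | OCC(O)C[C@@H]([C@H](O[Si](C)(C)C(C)(C)C)c1ccc(OCc2ccccc2)c(OC)c1)CO | intermediate (not isolated)
11 | (3R,4S)‑4‑[4‑(benzyloxy)‑3‑methoxyphenyl]‑4‑[(tert‑butyldimethylsilyl)oxy]‑3‑(hydroxymethyl)butanal | O=CC[C@@H]([C@H](O[Si](C)(C)C(C)(C)C)c1ccc(OCc2ccccc2)c(OC)c1)CO | intermediate (not isolated)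
12 | (4R)‑4‑[(S)‑[4‑(benzyloxy)‑3‑methoxyphenyl][(tert‑butyldimethylsilyl)oxy]methyl]oxolan‑2‑ol (anomer mixture) | OC1C[C@@H]([C@H](O[Si](C)(C)C(C)(C)C)c2ccc(OCc3ccccc3)c(OC)c2)CO1 | intermediate
13 | (R)‑4‑[(S)‑[4‑(benzyloxy)‑3‑methoxyphenyl][(tert‑butyldimethylsilyl)oxy]methyl]oxolan‑2‑one | O=C1C[C@@H]([C@H](O[Si](C)(C)C(C)(C)C)c2ccc(OCc3ccccc3)c(OC)c2)CO1 | intermediate
14 | lithium enolate of 13 (lithium 4‑substituted 4,5‑dihydrofuran‑2‑olate) | [Li+].[O-]C1=C[C@@H]([C@H](O[Si](C)(C)C(C)(C)C)c2ccc(OCc3ccccc3)c(OC)c2)CO1 | intermediate (not isolated)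
15 | (3S,4R)‑3‑[(R)‑[4‑(benzyloxy)‑3‑methoxyphenyl](hydroxy)methyl]‑4‑[(S)‑[4‑(benzyloxy)‑3‑methoxyphenyl][(tert‑butyldimethylsilyl)oxy]methyl]oxolan‑2‑one | COc1cc([C@@H](O[Si](C)(C)C(C)(C)C)[C@H]2COC(=O)[C@@H]2[C@@H](O)c2ccc(OCc3ccccc3)c(OC)c2)ccc1OCc1ccccc1 | intermediate
16 | (3S,4R)‑3‑[(R)‑[4‑(benzyloxy)‑3‑methoxyphenyl][(tert‑butyldimethylsilyl)oxy]methyl]‑4‑[(S)‑[4‑(benzyloxy)‑3‑methoxyphenyl][(tert‑butyldimethylsilyl)oxy]methyl]oxolan‑2‑one | COc1cc([C@@H](O[Si](C)(C)C(C)(C)C)[C@H]2COC(=O)[C@@H]2[C@@H](O[Si](C)(C)C(C)(C)C)c2ccc(OCc3ccccc3)c(OC)c2)ccc1OCc1ccccc1 | intermediate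
17 | (2R,3R)‑2‑[(S)‑[4‑(benzyloxy)‑3‑methoxyphenyl][(tert‑butyldimethylsilyl)oxy]methyl]‑3‑[(R)‑[4‑(benzyloxy)‑3‑methoxyphenyl][(tert‑butyldimethylsilyl)oxy]methyl]butane‑1,4‑diol | COc1cc([C@@H](O[Si](C)(C)C(C)(C)C)[C@@H](CO)[C@H](CO)[C@@H](O[Si](C)(C)C(C)(C)C)c2ccc(OCc3ccccc3)c(OC)c2)ccc1OCc1ccccc1 | intermediate
18 | (5R,6R)‑5‑[(S)‑Ar(OTBS)methyl]‑6‑[(R)‑Ar(OTBS)methyl]‑2,2,2‑triphenyl‑1,3,2λ5‑dioxaphosphepane | COc1cc([C@@H](O[Si](C)(C)C(C)(C)C)[C@H]2CO[P](c3ccccc3)(c3ccccc3)(c3ccccc3)OC[C@@H]2[C@@H](O[Si](C)(C)C(C)(C)C)c2ccc(OCc3ccccc3)c(OC)c2)ccc1OCc1ccccc1 | intermediate (not isolated)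
19 | (3R,4R)‑3‑[(S)‑[4‑(benzyloxy)‑3‑methoxyphenyl][(tert‑butyldimethylsilyl)oxy]methyl]‑4‑[(R)‑[4‑(benzyloxy)‑3‑methoxyphenyl][(tert‑butyldimethylsilyl)oxy]methyl]oxolane | COc1cc([C@@H](O[Si](C)(C)C(C)(C)C)[C@H]2COC[C@@H]2[C@@H](O[Si](C)(C)C(C)(C)C)c2ccc(OCc3ccccc3)c(OC)c2)ccc1OCc1ccccc1 | intermediate
20 | (S)‑[4‑(benzyloxy)‑3‑methoxyphenyl][(3R,4R)‑4‑[(R)‑[4‑(benzyloxy)‑3‑methoxyphenyl](hydroxy)methyl]oxolan‑3‑yl]methanol | COc1cc([C@@H](O)[C@H]2COC[C@@H]2[C@@H](O)c2ccc(OCc3ccccc3)c(OC)c2)ccc1OCc1ccccc1 | intermediate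
21 | 4‑[(S)‑hydroxy[(3R,4R)‑4‑[(R)‑hydroxy(4‑hydroxy‑3‑methoxyphenyl)methyl]oxolan‑3‑yl]methyl]‑2‑methoxyphenol | COc1cc([C@@H](O)[C@H]2COC[C@@H]2[C@@H](O)c2ccc(O)c(OC)c2)ccc1O | target

**Totals**
Total steps: 12. Longest linear sequence: 12 steps (1 → 21).

**Three steps most likely to fail**

Step 7 (anti:syn ratio at C7′ in the lactone aldol; trans at C8′ is secure, but the carbinol selectivity of lithium lactone enolates with aryl aldehydes is often only moderate). The fallback sets out from 15, taken as the unseparated mixture with its C7′ epimer, and comes back at 15. Dess–Martin periodinane (NaHCO3, CH2Cl2) converges both epimers on the single β‑keto lactone (3S,4R)‑3‑[4‑(benzyloxy)‑3‑methoxybenzoyl]‑4‑[(S)‑Ar(OTBS)methyl]oxolan‑2‑one F1, whose C3 is trans in its stable form. The aryl ketone is then reduced under catalyst control by Noyori transfer hydrogenation, RuCl[(R,R)‑TsDPEN](p‑cymene) in HCO2H/Et3N, the catalyst enantiomer that gives (R)‑1‑arylalkanols. The C7′ centre is then set by the catalyst and not by the aldol transition state.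

Step 12 (over‑reduction: hydrogenolysis of the free, electron‑rich benzylic C–OH bonds alongside the benzyl ethers). The fallback sets out from 19 and comes back at 21. The benzyl ethers are hydrogenolysed first (H2, Pd/C, EtOAc), while both benzylic oxygens still carry bulky TBS groups that block C–O hydrogenolysis. This gives (3R,4R)‑3‑[(S)‑(4‑hydroxy‑3‑methoxyphenyl)(OTBS)methyl]‑4‑[(R)‑(4‑hydroxy‑3‑methoxyphenyl)(OTBS)methyl]oxolane F2, which is desilylated with AcOH‑buffered TBAF in THF to give 21.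

Step 4 (endocyclic attack on the oxazolidinone ring in place of exocyclic cleavage, because the acyl group of 8 is α‑branched and carries a bulky β‑silyloxy group). The fallback sets out from 7 and comes back at 9. The unprotected aldol adduct is transaminated with MeONHMe·HCl/AlMe3 (CH2Cl2, 0 °C), the free β‑hydroxyl directing the aluminium amide to the exocyclic carbonyl, to give (S)‑2‑[(S)‑Ar(hydroxy)methyl]‑N‑methoxy‑N‑methylpent‑4‑enamide F3. This is silylated (TBSOTf, 2,6‑lutidine) to (S)‑2‑[(S)‑Ar(OTBS)methyl]‑N‑methoxy‑N‑methylpent‑4‑enamide F4 and reduced with DIBAL‑H (THF, −78 °C) to (S)‑2‑[(S)‑Ar(OTBS)methyl]pent‑4‑enal F5. The aldehyde is reduced at once with NaBH4 (MeOH, 0 °C) to 9, before its α‑centre can epimerise.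

**Further compounds**
F1 | step 7 | (3S,4R)‑3‑[4‑(benzyloxy)‑3‑methoxybenzoyl]‑4‑[(S)‑[4‑(benzyloxy)‑3‑methoxyphenyl][(tert‑butyldimethylsilyl)oxy]methyl]oxolan‑2‑one | COc1cc([C@@H](O[Si](C)(C)C(C)(C)C)[C@H]2COC(=O)[C@@H]2C(=O)c2ccc(OCc3ccccc3)c(OC)c2)ccc1OCc1ccccc1
F2 | step 12 | 4‑[(S)‑[(tert‑butyldimethylsilyl)oxy][(3R,4R)‑4‑[(R)‑[(tert‑butyldimethylsilyl)oxy](4‑hydroxy‑3‑methoxyphenyl)methyl]oxolan‑3‑yl]methyl]‑2‑methoxyphenol | COc1cc([C@@H](O[Si](C)(C)C(C)(C)C)[C@H]2COC[C@@H]2[C@@H](O[Si](C)(C)C(C)(C)C)c2ccc(O)c(OC)c2)ccc1O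
F3 | step 4 | (S)‑2‑[(S)‑[4‑(benzyloxy)‑3‑methoxyphenyl](hydroxy)methyl]‑N‑methoxy‑N‑methylpent‑4‑enamide | C=CC[C@@H]([C@H](O)c1ccc(OCc2ccccc2)c(OC)c1)C(=O)N(C)OC
F4 | step 4 | (S)‑2‑[(S)‑[4‑(benzyloxy)‑3‑methoxyphenyl][(tert‑butyldimethylsilyl)oxy]methyl]‑N‑methoxy‑N‑methylpent‑4‑enamide | C=CC[C@@H]([C@H](O[Si](C)(C)C(C)(C)C)c1ccc(OCc2ccccc2)c(OC)c1)C(=O)N(C)OC
F5 | step 4 | (S)‑2‑[(S)‑[4‑(benzyloxy)‑3‑methoxyphenyl][(tert‑butyldimethylsilyl)oxy]methyl]pent‑4‑enal | C=CC[C@@H]([C@H](O[Si](C)(C)C(C)(C)C)c1ccc(OCc2ccccc2)c(OC)c1)C=O
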